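## The problem

The target **18** is an achiral methyl benzoate with four ring substituents: the ester on C1, a free hydroxyl on C2, a methyl ether on C4 and an unbranched twenty-carbon chain on C6, with C3 and C5 unsubstituted. There is no ring fusion and no stereocenter, so the task is one of placement: four groups in the right positions, and two resorcinol oxygens told apart, the one beside the ester free and the one para to it methylated. The ester is flanked on both sides (C2 oxygen, C6 chain), so late carboxylation or esterification is unattractive and the C1 carbonyl is best brought in already as the methyl ester. The ester should never be hydrolysed, because the free β-resorcylic acid decarboxylates readily, and the electron-rich ring must be kept from strong electrophiles and oxidants. The C20 chain makes every intermediate that carries it waxy and hard to purify, so it should arrive late from a cheap, even-numbered lipid building block. The enabling feature is that the ester carbon on C1 and the first chain carbon on C6 are carbon substituents on neighbouring ring atoms, with the C2 oxygen directly beside C1. An aryne spanning C1–C6 that already carries the C2 and C4 oxygens can take both carbons from one malonate molecule, and the C2 oxygen decides which end receives which. The same C2 oxygen lies next to the ester carbonyl, so its methyl ether can be singled out at the end by chelation.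

## Retrosynthesis

**18 to 17.** The last disconnection is the O–CH3 bond at C2: the free phenol of **18** is traced back to the dimethyl ether **17**. Carrying both oxygens as methyl ethers keeps the ring free of acidic protons through the aryne and ylide steps and lets the route start from a symmetrical phenol. Putting two different protecting groups on the oxygens from the start would give up that symmetry. The forward step must remove one methyl group only, the one whose oxygen can chelate with the ester carbonyl.

**17 to 16 to 14 and 13.** The chain is cut between its second and third carbon atoms counted from the ring, as a C=C bond in **16**. A cut at the ring–chain bond would demand an sp2–sp3 coupling beside the ester, and a cut one bond further in would need a benzylic carbanion next to an ester. The chosen cut uses exactly the two-carbon acetate arm that the key step leaves on the ring, at the aldehyde oxidation level in **14**. It puts the other eighteen carbons into the phosphonium salt **13**, which comes from the commodity bromide **12**. A C30 compound becomes a C12 aromatic and a C18 lipid. The olefination must be faster than enolisation of the aldehyde; the alkene geometry does not matter because it is hydrogenated.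

**14 to 11.** The aldehyde is traced to the aliphatic ester of diester **11**, a change of oxidation level only. The forward reaction must reduce the open arylacetate ester and leave the doubly flanked benzoate alone.

**11 to 8 and 9 (through 10).** The C6–CH2 bond and the C1–CO2Me bond are cut together, which returns **11** to the aryne **10** and dimethyl malonate **9**. Stepwise alternatives (formylating and oxidising an arylacetate, or carboxylating ortho to an existing side chain) cost more operations and raise their own regiochemical questions. The double cut takes both carbon substituents from one cheap molecule and sets them ortho to each other by construction. The precursor **8** is a trisubstituted benzene derived from a symmetrical phenol. The forward reaction needs the malonate carbanion to attack the aryne carbon remote from the flanking methoxy group, and acyl transfer to the resulting aryl anion must beat protonation.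

**8 to 6 to 2 to 1.** The O–S bond of the triflate and the C–Si bond are cut, leading through silyl carbamate **6** and carbamate **2** to 3,5-dimethoxyphenol **1**. The silyl group must sit between the phenol oxygen and a methoxy group. In **2** both ortho positions are equivalent and each is activated by the carbamate and one methoxy group, so directed metalation has only to prefer them over the position between the two methoxy groups.

**13 to 12.** The C–P bond is cut, giving 1-bromooctadecane **12**.

## Roads not taken

**Alternative 1:** The ring is opened at C1–C2 and C2–C3, so that C2 is supplied by carbon monoxide A2 and the other five ring carbons by the acyclic enyne ester A1, methyl (2E)-4-acetoxy-3-icosylhex-2-en-5-ynoate. In the forward step [RhCl(CO)2]2 would trigger 1,2-acetoxy migration, insert A2 between the alkyne terminus and the alkene terminus, and close the ring to the phenol A3, methyl 4-acetoxy-2-icosyl-6-hydroxybenzoate.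

- Merits: the C2 hydroxyl is born free and the C4 oxygen already differentiated as an acetate. All four substituents are fixed by the open chain, so no aromatic regiochemistry has to be controlled.
- Weak points: A1 is not a simple precursor. It needs a trisubstituted β-alkyl acrylate of defined geometry, a propargylic acetate and the C20 chain from the first step. The alkene terminus that must bond to the carbonyl carbon carries an ester, an electron-poor and more substituted partner than this benzannulation is usually asked to accept. The acetate must then be exchanged for a methyl ether in two further operations next to a free phenol.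
- Comparison: this route is better at differentiating the two oxygens. The chosen plan answers with a key step on a close substrate class, cheap aromatic starting materials, a chain that enters only at step 7, and a final demethylation steered by chelation.

**Alternative 2:** The C1–C6 ring bond is cut, unfolding the ring into the triketo ester A5, methyl 3,5,7-trioxoheptacosanoate, itself released from the diketo-dioxinone A4, 6-(2,4-dioxotetracosyl)-2,2-dimethyl-4H-1,3-dioxin-4-one. Heating A4 in the ester-forming alcohol, then carbonate base and acid, would give A5, aldol closure of C2 onto the C7 ketone and aromatisation to the resorcylate A6, methyl 2-icosyl-4,6-dihydroxybenzoate.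

- Merits: the sequence is short, biomimetic and free of protecting groups. One para-selective O-methylation of A6 would finish the synthesis, because the ortho hydroxyl is hydrogen-bonded to the ester. In step count this road is shorter than the chosen one, and it has no aryne regiochemistry to secure.
- Weak points: the chain must enter as an odd-numbered C21 acyl unit, which is far less accessible than the C18 bromide **12**. The polycarbonyl intermediates are tautomeric, greasy and hard to purify. Aldol closure competes with Claisen-type closure to pyrone or acylphloroglucinol isomers. The final mono-methylation can overshoot.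
- Comparison: against the shorter sequence, the chosen plan offers small, easily purified aromatic intermediates up to the olefination, a cheap even-numbered chain source, and regiochemistry fixed by a covalent framework and not by enolate equilibria.

**Alternative 3:** The ring is cut at C3–C4 and C5–C6, giving the pyrone A7, methyl 2-icosyl-4-methoxy-6-oxo-6H-pyran-3-carboxylate, and the ketene acetal A8, 1,1-dimethoxyethene. Inverse-demand Diels–Alder addition, decarboxylative cycloreversion and loss of one methoxy group would give A9, methyl 2-icosyl-4,6-dimethoxybenzoate, which is the same compound as **17**.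

- Merits: it converges on the penultimate compound of the chosen route and would share its last step. The polarisation of the pyrone sets the regiochemistry.
- Weak points: the 4-methoxy group makes the pyrone a poorer electron-deficient diene. The diene terminus that must accept the nucleophilic carbon of A8 is the fully substituted one bearing the C20 chain, so forcing temperatures are likely, with a partner that hydrolyses and polymerises easily. A7 is itself a multistep target, needing again a C21 acyl unit and a regioselective O-methylation of a 4-hydroxypyrone.
- Comparison: if the cycloaddition worked it would reach **17** in fewer operations than the eight steps used here. The chosen plan relies instead on a ring-substitution event with direct analogy and on purchasable precursors.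

Key step: step 4

Assumption: alkene **16** is drawn as the Z isomer expected from a salt-free unstabilised ylide; any E isomer formed alongside converges on **17** in step 8.

## Route

Step 1
Reactants: 1 3,5-dimethoxyphenol
Product: 2 3,5-dimethoxyphenyl N-isopropylcarbamate
Conditions: i-PrNCO, Et3N (cat.), CH2Cl2, rt
Reagents that add atoms: isopropyl isocyanate, CC(C)N=C=O
Why: Amine-catalysed addition of the phenol O–H across the isocyanate (carbamoylation) is clean for electron-rich phenols; the N-monoalkyl carbamate is chosen because it directs ortho-metalation and can later be removed under mild base.

Step 2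
Reactants: 2 3,5-dimethoxyphenyl N-isopropylcarbamate
Product: 6 3,5-dimethoxy-2-(trimethylsilyl)phenyl N-isopropylcarbamate, via N-silyl carbamate 3 (not isolated), via aryllithium 4 (not isolated), via bis-silyl carbamate 5 (not isolated)
Conditions: TBSOTf, TMEDA, Et2O, 0 °C to rt; n-BuLi (2.2 equiv), TMEDA, −78 °C; Me3SiCl, −78 °C to rt; aq. NaHSO4
Reagents that add atoms: chlorotrimethylsilane, C[Si](C)(C)Cl; tert-butyldimethylsilyl triflate, CC(C)(C)[Si](C)(C)OS(=O)(=O)C(F)(F)F (its silyl group is carried only by 3, 4 and 5 and is lost on work-up)
Why: Directed ortho-metalation of an O-aryl carbamate after in situ N-silylation, which masks the N–H and blocks loss of isocyanate; one equivalent of n-BuLi neutralises the ammonium triflate and the second lithiates C2, the site activated jointly by the carbamate and the neighbouring methoxy group. Me3SiCl traps the aryllithium at −78 °C before carbamoyl migration can occur, and the acidic work-up cleaves only the N–Si bond.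

Step 3
Reactants: 6 3,5-dimethoxy-2-(trimethylsilyl)phenyl N-isopropylcarbamate
Product: 8 3,5-dimethoxy-2-(trimethylsilyl)phenyl trifluoromethanesulfonate, via silyl phenol 7 (not isolated)
Conditions: DBU, Et2NH, MeCN, 40 °C; then PhNTf2, rt
Reagents that add atoms: N-phenylbis(trifluoromethanesulfonimide), O=S(=O)(N(c1ccccc1)S(=O)(=O)C(F)(F)F)C(F)(F)F
Why: DBU deprotonates the carbamate N–H and the anion expels the phenoxide (E1cB cleavage), the isopropyl isocyanate set free being scavenged by Et2NH as a urea. The phenoxide is triflated in the same pot by PhNTf2, a mild triflyl donor that leaves the acid-sensitive aryl–silicon bond intact.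

Step 4
Reactants: 8 3,5-dimethoxy-2-(trimethylsilyl)phenyl trifluoromethanesulfonate; 9 dimethyl malonate
Product: 11 methyl 2-(2-methoxy-2-oxoethyl)-4,6-dimethoxybenzoate, via 3,5-dimethoxybenzyne 10 (not isolated)
Conditions: CsF, MeCN, 80 °C (9 in excess)
Reagents that add atoms: none
Why: Fluoride attacks silicon in 8 and the ortho triflate leaves, giving aryne 10 slowly because CsF is sparingly soluble in MeCN, so its stationary concentration stays low. Fluoride also deprotonates 9, and the malonate carbanion adds to the aryne carbon remote from the flanking methoxy group, the carbon that becomes C6 of the target. This is the orientation known for 3-alkoxyarynes: the distal carbon is the flatter, more electrophilic one, and the aryl anion developing at the proximal carbon is stabilised inductively by the adjacent C–O bond. The aryl anion then attacks an ester carbonyl of the malonate unit (4-exo-trig) to give a benzocyclobutenoxide, which fragments by C–C cleavage to the benzoate on C1 and the acetate enolate on C6, protonated on work-up. The net result is insertion of the aryne into a C–C sigma bond of 9, the acyl-alkylation of arynes known for malonates and beta-keto esters, including alkoxy-substituted arynes. The four-membered ring is only transient; no ring remains in 11 and no stereocenter is formed. The selectivity needed is regiochemical and is secured by the methoxy group beside the aryne bond, which the second methoxy group, meta to the site of attack, does not oppose. Using 9 in excess keeps the less acidic product 11 from competing as a nucleophile for 10.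

Step 5
Reactants: 12 1-bromooctadecane
Product: 13 octadecyltriphenylphosphonium bromide
Conditions: PPh3, MeCN, reflux
Reagents that add atoms: triphenylphosphine, c1ccc(cc1)P(c1ccccc1)c1ccccc1
Why: SN2 quaternisation of triphenylphosphine by an unhindered primary bromide; the salt is freed from excess reagents by trituration and dried before use.

Step 6
Reactants: 11 methyl 2-(2-methoxy-2-oxoethyl)-4,6-dimethoxybenzoate
Product: 14 methyl 2,4-dimethoxy-6-(2-oxoethyl)benzoate
Conditions: i-Bu2AlH (1.1 equiv), CH2Cl2, −78 °C; MeOH, then aq. KNaC4H4O6
Reagents that add atoms: none
Why: Partial ester reduction with i-Bu2AlH at −78 °C stops at the tetrahedral aluminium hemiacetal, which gives the aldehyde only on work-up. The arylacetate ester is open and unconjugated, whereas the benzoate is flanked by two ortho substituents and is expected to stay untouched; 14 is used at once in step 7.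

Step 7
Reactants: 14 methyl 2,4-dimethoxy-6-(2-oxoethyl)benzoate; 13 octadecyltriphenylphosphonium bromide
Product: 16 methyl 2-[(2Z)-icos-2-en-1-yl]-4,6-dimethoxybenzoate, via octadecylidenetriphenylphosphorane 15 (not isolated)
Conditions: 13, NaN(SiMe3)2, THF, 0 °C; then 14, −78 °C to rt
Reagents that add atoms: none
Why: Wittig olefination with a salt-free unstabilised ylide, which should add to the aldehyde at −78 °C faster than it enolises it and gives mainly the Z-alkene through the kinetically formed cis-oxaphosphetane. The geometry is of no consequence because the double bond is hydrogenated next, and the hindered benzoate does not react with the ylide.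

Step 8
Reactants: 16 methyl 2-[(2Z)-icos-2-en-1-yl]-4,6-dimethoxybenzoate
Product: 17 methyl 2-icosyl-4,6-dimethoxybenzoate
Conditions: H2 (1 atm), Pd/C, EtOAc, rt
Reagents that add atoms: none
Why: Heterogeneous catalytic hydrogenation of an unhindered disubstituted alkene; the aryl methyl ethers and the ester are inert, and either alkene isomer gives the same saturated chain.

Step 9
Reactants: 17 methyl 2-icosyl-4,6-dimethoxybenzoate
Product: 18 methyl 2-hydroxy-6-icosyl-4-methoxybenzoate
Conditions: BCl3, CH2Cl2, −78 to 0 °C; aq. NaHCO3
Reagents that add atoms: none
Why: Chelation-controlled ether cleavage: BCl3 binds the ester carbonyl and the ortho methoxy oxygen in a six-membered chelate and chloride removes that methyl group as chloromethane. The unchelated para methyl ether and the methyl ester should survive at low temperature.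

## Compound list

1 | 3,5-dimethoxyphenol | COc1cc(O)cc(OC)c1 | starting material
2 | 3,5-dimethoxyphenyl N-isopropylcarbamate | CC(C)NC(=O)Oc1cc(OC)cc(OC)c1 | intermediate
3 | 3,5-dimethoxyphenyl N-(tert-butyldimethylsilyl)-N-isopropylcarbamate | CC(C)N(C(=O)Oc1cc(OC)cc(OC)c1)[Si](C)(C)C(C)(C)C | intermediate (not isolated)
4 | [2-({(tert-butyldimethylsilyl)(isopropyl)carbamoyl}oxy)-4,6-dimethoxyphenyl]lithium | [Li]c1c(OC)cc(OC)cc1OC(=O)N(C(C)C)[Si](C)(C)C(C)(C)C | intermediate (not isolated)
5 | 3,5-dimethoxy-2-(trimethylsilyl)phenyl N-(tert-butyldimethylsilyl)-N-isopropylcarbamate | CC(C)N(C(=O)Oc1cc(OC)cc(OC)c1[Si](C)(C)C)[Si](C)(C)C(C)(C)C | intermediate (not isolated)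
6 | 3,5-dimethoxy-2-(trimethylsilyl)phenyl N-isopropylcarbamate | CC(C)NC(=O)Oc1cc(OC)cc(OC)c1[Si](C)(C)C | intermediate
7 | 3,5-dimethoxy-2-(trimethylsilyl)phenol (present as its amidinium phenoxide) | COc1cc(O)c([Si](C)(C)C)c(OC)c1 | intermediate (not isolated)
8 | 3,5-dimethoxy-2-(trimethylsilyl)phenyl trifluoromethanesulfonate | COc1cc(OC)c([Si](C)(C)C)c(OS(=O)(=O)C(F)(F)F)c1 | intermediate
9 | dimethyl malonate | COC(=O)CC(=O)OC | starting material
10 | 3,5-dimethoxybenzyne (1,2-didehydro-3,5-dimethoxybenzene) | COC1=CC(OC)=CC#C1 | intermediate (not isolated)
11 | methyl 2-(2-methoxy-2-oxoethyl)-4,6-dimethoxybenzoate | COC(=O)Cc1cc(OC)cc(OC)c1C(=O)OC | intermediate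
12 | 1-bromooctadecane | CCCCCCCCCCCCCCCCCCBr | starting material
13 | octadecyltriphenylphosphonium bromide | CCCCCCCCCCCCCCCCCC[P+](c1ccccc1)(c1ccccc1)c1ccccc1.[Br-] | intermediate
14 | methyl 2,4-dimethoxy-6-(2-oxoethyl)benzoate | COC(=O)c1c(CC=O)cc(OC)cc1OC | intermediate
15 | octadecylidenetriphenylphosphorane | CCCCCCCCCCCCCCCCCC=P(c1ccccc1)(c1ccccc1)c1ccccc1 | intermediate (not isolated)
16 | methyl 2-[(2Z)-icos-2-en-1-yl]-4,6-dimethoxybenzoate | CCCCCCCCCCCCCCCCC/C=C\Cc1cc(OC)cc(OC)c1C(=O)OC | intermediate
17 | methyl 2-icosyl-4,6-dimethoxybenzoate | CCCCCCCCCCCCCCCCCCCCc1cc(OC)cc(OC)c1C(=O)OC | intermediate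
18 | methyl 2-hydroxy-6-icosyl-4-methoxybenzoate | CCCCCCCCCCCCCCCCCCCCc1cc(OC)cc(O)c1C(=O)OC | target

## Step count and least certain steps

Total: 9 steps. Longest linear sequence: 8 steps (steps 1, 2, 3, 4, 6, 7, 8, 9). Step 5 is a one-step branch from **12**.

**Step 4 (key step).** The most likely failure is protonation of the aryl anion before it transfers the acyl group, which leaves plain α-arylation of the malonate. Addition with the reverse orientation, or further arylation of the product enolate, would also erode the yield. The fallback builds the same diester by classical electrophilic substitution and sets out from **9**: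
- Arylation of **9** with commercial 1-bromo-3,5-dimethoxybenzene (Pd(OAc)2, P(t-Bu)3, K3PO4, toluene) gives dimethyl 2-(3,5-dimethoxyphenyl)malonate F1.
- Dealkoxycarbonylation with LiCl in wet DMSO gives methyl 2-(3,5-dimethoxyphenyl)acetate F2.
- Vilsmeier–Haack formylation (POCl3, DMF) para to one methoxy group and ortho to the side chain gives methyl 2-(2-formyl-3,5-dimethoxyphenyl)acetate F3.
- Oxidation with NaClO2 and NaH2PO4 gives 2,4-dimethoxy-6-(2-methoxy-2-oxoethyl)benzoic acid F4.
- Methylation with MeI and K2CO3 returns to the route at **11**.

**Step 7.** The ylide is a strong base and the CH2 group of **14** is both benzylic and α to the aldehyde, so enolisation followed by self-condensation may outrun olefination. The fallback avoids carbonyl olefination and sets out from **14**: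
- Reduction with NaBH4 at 0 °C gives methyl 2-(2-hydroxyethyl)-4,6-dimethoxybenzoate F5, kept cold and neutral so that it does not close onto the hindered ester.
- CBr4 and PPh3 convert it to methyl 2-(2-bromoethyl)-4,6-dimethoxybenzoate F6.
- Coupling with octadecylmagnesium bromide F7 (from **12** and magnesium) under Li2CuCl4 catalysis in THF at −20 °C joins the two sp3 carbons and returns to the route at **17**, so step 8 is no longer needed.

**Step 6.** Collapse of the aluminium hemiacetal before the quench would lead to over-reduction to the alcohol, and some attack at the benzoate cannot be excluded. The fallback separates the two esters by hydrolysis and sets out from **11**: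
- One equivalent of LiOH in aqueous THF should saponify only the open ester, giving 2-[3,5-dimethoxy-2-(methoxycarbonyl)phenyl]acetic acid F8.
- Coupling with ethanethiol by a carbodiimide gives methyl 2-[2-(ethylsulfanyl)-2-oxoethyl]-4,6-dimethoxybenzoate F9.
- Fukuyama reduction (Et3SiH, Pd/C, acetone) stops cleanly at the aldehyde and returns to the route at **14**.

**Step 9.** Cleavage may not stop after the chelated ether, so that the para ether is lost as well, or it may stall at partial conversion. The fallback gives up the selective cleavage for a selective alkylation and sets out from **17**:
- Excess BBr3 in CH2Cl2 removes both ether methyl groups, giving methyl 2,4-dihydroxy-6-icosylbenzoate F10.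
- One equivalent of MeI with K2CO3 in acetone methylates only the para hydroxyl, because the ortho hydroxyl is hydrogen-bonded to the ester, and returns to the route at **18**.

**Step 2.** Metalation between the two methoxy groups, or migration of the carbamoyl group to carbon on warming, would divert material. The fallback places the silicon by halogen–metal exchange and sets out from **1**:
- Bromination with N-bromosuccinimide in CH2Cl2 at −78 °C, followed by separation from the para isomer, gives 2-bromo-3,5-dimethoxyphenol F11.
- Silylation of the oxygen with (Me3Si)2NH gives (2-bromo-3,5-dimethoxyphenoxy)trimethylsilane F12.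
- n-BuLi at −100 °C effects bromine–lithium exchange and migration of silicon from oxygen to carbon, and Tf2O traps the phenoxide. This returns to the route at **8** and replaces steps 1 to 3.

## Further compounds

F1 | step 4 | dimethyl 2-(3,5-dimethoxyphenyl)malonate | COC(=O)C(c1cc(OC)cc(OC)c1)C(=O)OC
F2 | step 4 | methyl 2-(3,5-dimethoxyphenyl)acetate | COC(=O)Cc1cc(OC)cc(OC)c1
F3 | step 4 | methyl 2-(2-formyl-3,5-dimethoxyphenyl)acetate | COC(=O)Cc1cc(OC)cc(OC)c1C=O
F4 | step 4 | 2,4-dimethoxy-6-(2-methoxy-2-oxoethyl)benzoic acid | COC(=O)Cc1cc(OC)cc(OC)c1C(=O)O
F5 | step 7 | methyl 2-(2-hydroxyethyl)-4,6-dimethoxybenzoate | COC(=O)c1c(CCO)cc(OC)cc1OC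
F6 | step 7 | methyl 2-(2-bromoethyl)-4,6-dimethoxybenzoate | COC(=O)c1c(CCBr)cc(OC)cc1OC
F7 | step 7 | octadecylmagnesium bromide | CCCCCCCCCCCCCCCCCC[Mg]Br
F8 | step 6 | 2-[3,5-dimethoxy-2-(methoxycarbonyl)phenyl]acetic acid | OC(=O)Cc1cc(OC)cc(OC)c1C(=O)OC
F9 | step 6 | methyl 2-[2-(ethylsulfanyl)-2-oxoethyl]-4,6-dimethoxybenzoate | CCSC(=O)Cc1cc(OC)cc(OC)c1C(=O)OC
F10 | step 9 | methyl 2,4-dihydroxy-6-icosylbenzoate | CCCCCCCCCCCCCCCCCCCCc1cc(O)cc(O)c1C(=O)OC
F11 | step 2 | 2-bromo-3,5-dimethoxyphenol | COc1cc(O)c(Br)c(OC)c1
F12 | step 2 | (2-bromo-3,5-dimethoxyphenoxy)trimethylsilane | COc1cc(O[Si](C)(C)C)c(Br)c(OC)c1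
A1 | alternative 1 | methyl (2E)-4-acetoxy-3-icosylhex-2-en-5-ynoate (racemic) | C#CC(OC(C)=O)/C(CCCCCCCCCCCCCCCCCCCC)=C/C(=O)OC
A2 | alternative 1 | carbon monoxide | [C-]#[O+]
A3 | alternative 1 | methyl 4-acetoxy-2-icosyl-6-hydroxybenzoate | CCCCCCCCCCCCCCCCCCCCc1cc(OC(C)=O)cc(O)c1C(=O)OC
A4 | alternative 2 | 6-(2,4-dioxotetracosyl)-2,2-dimethyl-4H-1,3-dioxin-4-one | CCCCCCCCCCCCCCCCCCCCC(=O)CC(=O)CC1=CC(=O)OC(C)(C)O1
A5 | alternative 2 | methyl 3,5,7-trioxoheptacosanoate | CCCCCCCCCCCCCCCCCCCCC(=O)CC(=O)CC(=O)CC(=O)OC
A6 | alternative 2 | methyl 2-icosyl-4,6-dihydroxybenzoate | CCCCCCCCCCCCCCCCCCCCc1cc(O)cc(O)c1C(=O)OC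
A7 | alternative 3 | methyl 2-icosyl-4-methoxy-6-oxo-6H-pyran-3-carboxylate | CCCCCCCCCCCCCCCCCCCCc1oc(=O)cc(OC)c1C(=O)OC
A8 | alternative 3 | 1,1-dimethoxyethene | C=C(OC)OC
A9 | alternative 3 | methyl 2-icosyl-4,6-dimethoxybenzoate | CCCCCCCCCCCCCCCCCCCCc1cc(OC)cc(OC)c1C(=O)OC
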